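**Retrosynthetic overview**

1. The target is read as a (2S,3S,4S,5R)-2,5-diaryl-3,4-dimethyloxolane (2-aryl/3-Me trans, Me/Me trans, 4-Me/5-aryl cis, aryls cis). The C2 aryl (fragment A) carries the (1R,2S) chain and the C5 aryl (fragment B) the (1R,2R) chain.
2. Both carbinols come from one double CBS reduction of bis-ketone 16; both ketones come from diester 12 in one pot (Weinreb amide, then aryl Grignard).
3. Key step: oxolane 12 by 5-exo radical closure of the mixed O,S-acetal 11, forming the C4–C5 bond and both remaining ring centres. This is the only ring built (step 6); the four benzene rings are bought.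
4. 11 comes from homoallylic alcohol 5 (A) and the thionium ion of dithioacetal 9 (B); 5 comes from catalytic anti-crotylboration of aldehyde 3.
5. 3 and 7 come from vanillin and (R)- or (S)-methyl lactate by Mitsunobu inversion, which sets both ether centres and makes A and B different from the first step.

Assumption: (S)-TRIP is taken to direct si-face attack on aryl aldehydes (mirror image of the re-face sense recalled for the (R)-catalyst); if the sense is opposite, (R)-TRIP is used with no other change.

**Step 1**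
Reactants: 1 vanillin; 2 methyl (R)-lactate
Product: 3 methyl (2S)-2-(4-formyl-2-methoxyphenoxy)propanoate
Conditions: PPh3, DIAD, THF, 0 °C → rt
Reagents that add atoms: methyl (R)-lactate (2), C[C@@H](O)C(=O)OC
Why: Mitsunobu etherification of the acidic phenol with the secondary lactate alcohol is an SN2 displacement with clean inversion, so (R)-lactate gives the (S)-aryloxypropanoate that becomes the ether carbon of the (1R,2S) chain.

**Step 2**
Reactants: 3 methyl (2S)-2-(4-formyl-2-methoxyphenoxy)propanoate; 4 (E)-crotylboronic acid pinacol ester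
Product: 5 methyl (2S)-2-{4-[(1S,2S)-1-hydroxy-2-methylbut-3-en-1-yl]-2-methoxyphenoxy}propanoate
Conditions: (S)-TRIP [(S)-3,3'-bis(2,4,6-triisopropylphenyl)-1,1'-binaphthyl-2,2'-diyl hydrogen phosphate] (5 mol %), 4 Å MS, toluene, −30 °C
Reagents that add atoms: (E)-crotylboronic acid pinacol ester (4), C/C=C/CB1OC(C)(C)C(C)(C)O1
Why: Chiral phosphoric acid-catalysed crotylboration through a Zimmerman–Traxler chair gives the anti adduct from the (E)-boronate, and the catalyst directs si-face attack so that both new centres are S (the future C2 and C3 of the oxolane), while the ester is inert to the neutral boronate.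

**Step 3**
Reactants: 1 vanillin; 6 methyl (S)-lactate
Product: 7 methyl (2R)-2-(4-formyl-2-methoxyphenoxy)propanoate
Conditions: PPh3, DIAD, THF, 0 °C → rt
Reagents that add atoms: methyl (S)-lactate (6), C[C@H](O)C(=O)OC
Why: The same Mitsunobu inversion on the enantiomeric lactate gives the (R)-aryloxypropanoate needed for the (1R,2R) chain of fragment B.

**Step 4**
Reactants: 7 methyl (2R)-2-(4-formyl-2-methoxyphenoxy)propanoate; 8 thiophenol
Product: 9 methyl (2R)-2-{4-[bis(phenylsulfanyl)methyl]-2-methoxyphenoxy}propanoate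
Conditions: PhSH (2.2 equiv), BF3·OEt2 (0.2 equiv), CH2Cl2, 0 °C → rt
Reagents that add atoms: thiophenol (8), Sc1ccccc1
Why: Lewis acid-catalysed dithioacetalisation of the electron-rich aldehyde proceeds under non-basic conditions that leave the α-aryloxy ester and its stereocentre untouched.

**Step 5**
Reactants: 5 methyl (2S)-2-{4-[(1S,2S)-1-hydroxy-2-methylbut-3-en-1-yl]-2-methoxyphenoxy}propanoate; 9 methyl (2R)-2-{4-[bis(phenylsulfanyl)methyl]-2-methoxyphenoxy}propanoate
Product: 11 mixed O,S-acetal in which the hydroxyl oxygen of 5 is bonded to the (phenylsulfanyl)benzylic carbon of fragment B (both epimers at that carbon), via thionium triflate 10 (not isolated)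
Conditions: 9 (1.3 equiv), MeOTf (1.25 equiv), 2,6-di-tert-butyl-4-methylpyridine (2 equiv), 4 Å MS, CH2Cl2, 0 °C, 1 h; then 5 (1.0 equiv), −40 → 0 °C; Et3N quench
Reagents that add atoms: none
Why: S-Methylation of one sulfur by MeOTf expels thioanisole and leaves an aryl-stabilised thionium ion that the secondary alcohol captures at carbon (thioacetal-to-O,S-acetal exchange, a Pummerer-type thionium capture) under hindered-base buffering, so no oxocarbenium ion is formed, the homoallylic alcohol cannot scramble by 2-oxonia-Cope rearrangement, and the new acetal centre is erased in the next step.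

**Step 6**
Reactants: 11 mixed O,S-acetal
Product: 12 methyl (2S)-2-{2-methoxy-4-[(2S,3S,4S,5R)-5-{3-methoxy-4-[(2R)-1-methoxy-1-oxopropan-2-yl]oxyphenyl}-3,4-dimethyloxolan-2-yl]phenoxy}propanoate
Conditions: Bu3SnH (1.5 equiv, syringe pump over 8 h), AIBN (0.2 equiv), benzene (0.005 M), 80 °C
Reagents that add atoms: none
Why: Proposed new method: Bu3Sn• removes PhS to give an α-alkoxybenzyl radical that closes 5-exo-trig onto the vinyl group through a Beckwith–Houk chair with aryl A, the C3 methyl and aryl B all pseudo-equatorial, which places the new C4 methyl trans to the C3 methyl and cis to aryl B (so the two aryls end cis), and the primary radical is then reduced to the methyl group by Bu3SnH; the closest known reaction type is the Bu3SnH cyclisation of alkoxymethyl (2-oxahex-5-enyl) radicals from O,Se- or O,S-acetals to 3-methyloxolanes.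

**Step 7**
Reactants: 12 oxolane diester; 13 N,O-dimethylhydroxylamine hydrochloride; 14 3,4-dimethoxyphenylmagnesium bromide
Product: 16 (2S)-1-(3,4-dimethoxyphenyl)-2-{4-[(2S,3S,4S,5R)-5-(4-{[(2R)-1-(3,4-dimethoxyphenyl)-1-oxopropan-2-yl]oxy}-3-methoxyphenyl)-3,4-dimethyloxolan-2-yl]-2-methoxyphenoxy}propan-1-one, via bis-Weinreb amide 15 (not isolated)
Conditions: MeNHOMe·HCl (3 equiv), i-PrMgCl (6 equiv), THF, −20 °C; then 3,4-(MeO)2C6H3MgBr (5 equiv), −20 → 0 °C; aq NH4Cl
Reagents that add atoms: 3,4-dimethoxyphenylmagnesium bromide (14), COc1ccc([Mg]Br)cc1OC; N,O-dimethylhydroxylamine hydrochloride (13), CNOC.Cl (its atoms stay only in 15)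
Why: One-pot Weinreb ketone synthesis, in which the magnesium amide of MeNHOMe converts both esters into Weinreb amides and the aryl Grignard then adds once to each, the chelated tetrahedral intermediates surviving until the quench so that neither α-aryloxy centre is enolised.

**Step 8**
Reactants: 16 bis(α-aryloxy ketone)
Product: 17 (1R,2S)-1-(3,4-dimethoxyphenyl)-2-{4-[(2S,3S,4S,5R)-5-{4-[(1R,2R)-1-(3,4-dimethoxyphenyl)-1-hydroxypropan-2-yl]oxy-3-methoxyphenyl}-3,4-dimethyloxolan-2-yl]-2-methoxyphenoxy}propan-1-ol (target)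
Conditions: (R)-Me-CBS [(R)-1-methyl-3,3-diphenyltetrahydro-1H,3H-pyrrolo[1,2-c][1,3,2]oxazaborole] (1.0 equiv), BH3·SMe2 (2.4 equiv), THF, −20 °C; MeOH
Reagents that add atoms: none
Why: Corey–Bakshi–Shibata reduction under reagent control, with the aryl group as the large substituent, delivers hydride to the same face of both aryl ketones and gives the R carbinol at each (erythro beside the S ether centre, threo beside the R one) without touching the ether centres.

**Compound list**

1 | vanillin | COc1cc(C=O)ccc1O | starting material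
2 | methyl (R)-lactate | C[C@@H](O)C(=O)OC | starting material
3 | methyl (2S)-2-(4-formyl-2-methoxyphenoxy)propanoate | COC(=O)[C@H](C)Oc1ccc(C=O)cc1OC | intermediate
4 | (E)-crotylboronic acid pinacol ester | C/C=C/CB1OC(C)(C)C(C)(C)O1 | starting material
5 | methyl (2S)-2-{4-[(1S,2S)-1-hydroxy-2-methylbut-3-en-1-yl]-2-methoxyphenoxy}propanoate | COC(=O)[C@H](C)Oc1ccc([C@@H](O)[C@@H](C)C=C)cc1OC | intermediate
6 | methyl (S)-lactate | C[C@H](O)C(=O)OC | starting material
7 | methyl (2R)-2-(4-formyl-2-methoxyphenoxy)propanoate | COC(=O)[C@@H](C)Oc1ccc(C=O)cc1OC | intermediate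
8 | thiophenol | Sc1ccccc1 | starting material
9 | methyl (2R)-2-{4-[bis(phenylsulfanyl)methyl]-2-methoxyphenoxy}propanoate | COC(=O)[C@@H](C)Oc1ccc(C(Sc2ccccc2)Sc2ccccc2)cc1OC | intermediate
10 | {3-methoxy-4-[(2R)-1-methoxy-1-oxopropan-2-yl]oxyphenyl}methylidene(phenyl)sulfonium triflate | COC(=O)[C@@H](C)Oc1ccc(C=[S+]c2ccccc2)cc1OC.[O-]S(=O)(=O)C(F)(F)F | intermediate (not isolated)
11 | methyl (2S)-2-{2-methoxy-4-[(1S,2S)-1-({3-methoxy-4-[(2R)-1-methoxy-1-oxopropan-2-yl]oxyphenyl}(phenylsulfanyl)methoxy)-2-methylbut-3-en-1-yl]phenoxy}propanoate, both epimers at the O,S-acetal carbon | COC(=O)[C@H](C)Oc1ccc([C@@H](OC(Sc2ccccc2)c2ccc(O[C@H](C)C(=O)OC)c(OC)c2)[C@@H](C)C=C)cc1OC | intermediate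
12 | methyl (2S)-2-{2-methoxy-4-[(2S,3S,4S,5R)-5-{3-methoxy-4-[(2R)-1-methoxy-1-oxopropan-2-yl]oxyphenyl}-3,4-dimethyloxolan-2-yl]phenoxy}propanoate | COC(=O)[C@H](C)Oc1ccc([C@H]2O[C@@H](c3ccc(O[C@H](C)C(=O)OC)c(OC)c3)[C@@H](C)[C@@H]2C)cc1OC | intermediate
13 | N,O-dimethylhydroxylamine hydrochloride | CNOC.Cl | starting material
14 | 3,4-dimethoxyphenylmagnesium bromide | COc1ccc([Mg]Br)cc1OC | starting material
15 | (2S)-N-methoxy-2-{2-methoxy-4-[(2S,3S,4S,5R)-5-(3-methoxy-4-{[(2R)-1-[methoxy(methyl)amino]-1-oxopropan-2-yl]oxy}phenyl)-3,4-dimethyloxolan-2-yl]phenoxy}-N-methylpropanamide | CON(C)C(=O)[C@H](C)Oc1ccc([C@H]2O[C@@H](c3ccc(O[C@H](C)C(=O)N(C)OC)c(OC)c3)[C@@H](C)[C@@H]2C)cc1OC | intermediate (not isolated)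
16 | (2S)-1-(3,4-dimethoxyphenyl)-2-{4-[(2S,3S,4S,5R)-5-(4-{[(2R)-1-(3,4-dimethoxyphenyl)-1-oxopropan-2-yl]oxy}-3-methoxyphenyl)-3,4-dimethyloxolan-2-yl]-2-methoxyphenoxy}propan-1-one | COc1ccc(C(=O)[C@H](C)Oc2ccc([C@H]3O[C@@H](c4ccc(O[C@H](C)C(=O)c5ccc(OC)c(OC)c5)c(OC)c4)[C@@H](C)[C@@H]3C)cc2OC)cc1OC | intermediate
17 | (1R,2S)-1-(3,4-dimethoxyphenyl)-2-{4-[(2S,3S,4S,5R)-5-{4-[(1R,2R)-1-(3,4-dimethoxyphenyl)-1-hydroxypropan-2-yl]oxy-3-methoxyphenyl}-3,4-dimethyloxolan-2-yl]-2-methoxyphenoxy}propan-1-ol | COc1ccc([C@@H](O)[C@H](C)Oc2ccc([C@H]3O[C@@H](c4ccc(O[C@H](C)[C@H](O)c5ccc(OC)c(OC)c5)c(OC)c4)[C@@H](C)[C@@H]3C)cc2OC)cc1OC | target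

**Step count and risks**

Total step count: 8. Longest linear sequence: 6 steps (1 → 2 → 5 → 6 → 7 → 8; the branch 3 → 4 → 5 is equally long).

Most likely to fail, first: step 6. The stabilised α-alkoxybenzyl radical cyclises slowly and perhaps reversibly, so it may be reduced before ring closure, fragment to aldehyde 7 and a benzylic radical, leak to the 6-endo ring, or give poor selectivity at C5.

Second: step 5. Alcohol 5 is an electron-rich benzylic alcohol that can ionise, the thionium ion can arylate an electron-rich ring, and over-activation of 11 would open the oxocarbenium/oxonia-Cope channel. The fallback avoids any cationic acetal chemistry and any leaving group on the benzylic carbon; it sets out from 5 and 7 and comes back at 12, replacing steps 4 to 6. NaBH4 in MeOH at 0 °C reduces 7 to methyl (2R)-2-[4-(hydroxymethyl)-2-methoxyphenoxy]propanoate F1, and PBr3 gives methyl (2R)-2-[4-(bromomethyl)-2-methoxyphenoxy]propanoate F2. Ag2O-mediated benzylation of 5 with F2 (CH2Cl2, 4 Å MS) gives the benzyl ether methyl (2S)-2-{2-methoxy-4-[(1S,2S)-1-({3-methoxy-4-[(2R)-1-methoxy-1-oxopropan-2-yl]oxyphenyl}methoxy)-2-methylbut-3-en-1-yl]phenoxy}propanoate F3. A thiol-catalysed radical-chain cycloisomerisation (triisopropylsilanethiol 10 mol %, di-tert-butyl hyponitrite, benzene, 60 °C) abstracts a benzylic ether hydrogen, closes the same 5-exo ring and returns hydrogen from the thiol to give 12. Its weak point is competing abstraction at the other benzylic ether C–H, which cannot cyclise but could epimerise C2.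

Third: step 8. The two ether centres are antipodal while the two carbinols are homochiral, so one ketone is necessarily mismatched with the reagent and may give a low diastereomer ratio. The fallback sets the carbinol centres in a catalyst-controlled C–C bond formation instead of a hydride delivery; it sets out from 15 (isolated this time) and comes back at 17. DIBAL in THF at −78 °C reduces 15 to the dialdehyde (2S)-2-{2-methoxy-4-[(2S,3S,4S,5R)-5-{3-methoxy-4-[(2R)-1-oxopropan-2-yl]oxyphenyl}-3,4-dimethyloxolan-2-yl]phenoxy}propanal F4. The aryl(ethyl)zinc made from 3,4-dimethoxyphenylboronic acid and Et2Zn is then added with a catalytic chiral amino alcohol (3-exo-morpholinoisoborneol, the enantiomer that gives the R carbinols) in toluene at −10 °C to give 17. One of the two aldehyde additions is likewise mismatched with the substrate, so this is an alternative mode of control, not a guaranteed fix.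

**Further compounds**

F1 | step 5 | methyl (2R)-2-[4-(hydroxymethyl)-2-methoxyphenoxy]propanoate | COC(=O)[C@@H](C)Oc1ccc(CO)cc1OC
F2 | step 5 | methyl (2R)-2-[4-(bromomethyl)-2-methoxyphenoxy]propanoate | COC(=O)[C@@H](C)Oc1ccc(CBr)cc1OC
F3 | step 5 | methyl (2S)-2-{2-methoxy-4-[(1S,2S)-1-({3-methoxy-4-[(2R)-1-methoxy-1-oxopropan-2-yl]oxyphenyl}methoxy)-2-methylbut-3-en-1-yl]phenoxy}propanoate | COC(=O)[C@H](C)Oc1ccc([C@@H](OCc2ccc(O[C@H](C)C(=O)OC)c(OC)c2)[C@@H](C)C=C)cc1OC
F4 | step 8 | (2S)-2-{2-methoxy-4-[(2S,3S,4S,5R)-5-{3-methoxy-4-[(2R)-1-oxopropan-2-yl]oxyphenyl}-3,4-dimethyloxolan-2-yl]phenoxy}propanal | O=C[C@H](C)Oc1ccc([C@H]2O[C@@H](c3ccc(O[C@H](C)C=O)c(OC)c3)[C@@H](C)[C@@H]2C)cc1OC
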